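The solid substrate left at 10.0 s in Wednesday's run, 81% of the charge, is where the reading of these flasks begins.

| setting | Wednesday's | Tuesday's | flask |
|---|---|---|---|
| solid substrate | 1.2 M | 1.2 M | 1.2 M |
| reagent | 1.5 equiv (fed, over 8.0 s) | 2.2 equiv (fed, over 8.0 s) | 1.50 equiv (fed, over 8.0 s) |
| protic impurity | 0.12 M | 0.12 M | 0.120 M |
| remark | the very flask that is asked about, followed so far; the fed solution adds 0.50 times the starting volume | run made earlier; the fed solution adds 0.50 times the starting volume | the fed solution adds 0.50 times the starting volume |
| time |  |  | 3.0 min |

- Wednesday's (time / s: solid substrate / %, product / %): 10.0: 81, 2; 20.0: 68, 4; 30.0: 61, 10; 50.0: 42, 21; 60.0: 30, 23; 90.0: 11, 42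
- Tuesday's (time / s: solid substrate / %, product / %): 10.0: 81, 1; 25.0: 67, 8; 40.0: 51, 17; 60.0: 32, 30; 90.0: 8, 55; 120: 0, 69

(scatter of a reading: 2 percentage points)

- every charge counts on the volume at the start, and the solution that is fed holds the whole dose
- the earlier runs were read with a standard deviation of 2 percentage points
- at the start none of the solid substrate is in solution
- what has only dissolved of solid substrate counts as not reacted
- a reading or a percentage of product counts all its forms, free or not
- the reaction counts as stopped when no species that holds the solid substrate changes by six tenths of a point or more over the second half of the time

1. the state of affairs at 3.0 min: stopped, and by what, or still going (for what has run out or reacted, a solid counts together with what of it has only dissolved) (all of the solid substrate has reacted / the reagent has run out first / it is still moving)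
2. part of the solid substrate that has turned into other species by 3.0 min (what has only dissolved does not count)
3. amount of product at 3.0 min, in percent of the solid substrate charged

From that reading to 60.0 s, Wednesday's solid substrate falls by 51 percentage points along a nearly straight line. Run back to time zero, the line starts at 91.2%, which leaves a missing piece of 8.80% of the charge. The same reckoning on Tuesday's run, with more reagent, gives 9.20%, and each reading carries a scatter of 2 points.

The protic impurity is charged at 10.0% of the solid substrate. This ratio of charges, to which the two missing pieces point, is taken here as the side share: the fraction of the charge lost in the first seconds to a side reaction with the protic impurity, mole for mole, without passing through product.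

If dissolved substrate has no other outlet than product, then after those seconds the rate of conversion divided by the rate of product is one. Time drops out of that ratio, so on that assumption the flask's conversion equals product plus the side share at any later reading.

The forecast says it is still moving, with conversion at 75% (68% to 82%) and product at 75% (67% to 81%). Its ground for the impurity is “The impurity takes 0.1 equiv of reagent”. The reckoning here differs: it accepts the forecast's product but adds the side share, which puts conversion at 85.0%, above the forecast's high end.

The flask gives: it is still moving, conversion 85.2%, product 75.2%.

    solid substrate ⇌ dissolved substrate, rate k1*(cs1 - [dissolved substrate]) while solid is left; crystals form when [dissolved substrate] > cs1 (solubility = 0.910 M, k = 0.0100 s⁻¹)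
    dissolved substrate + reagent → product (k = 0.0190 M⁻¹ s⁻¹)
    crystals ⇌ product, rate k3*(cs3 - [product]) while solid is left; crystals form when [product] > cs3 (solubility = 0.350 M, k = 0.260 s⁻¹)
    solid substrate + protic impurity → quenched substrate (k = 3.80 M⁻¹ s⁻¹)

In the flask, 75.2% of product plus the side share makes 85.2%. The neighbour with 0.380 equiv of reagent reaches 28.0% of product, which with the side share makes 38.0%, its conversion being 38.0%. By the end of the feed at 0.133 min, the flask's protic impurity stood at 0% and quenched substrate at 10.0%. Dissolved substrate and reagent went on making product, half of that step's turnover up to the asked time being done by 1.37 min, and at 3.00 min the flask held solid substrate at 0%, dissolved substrate at 14.8%, and 50% of the reagent charge, with crystals at 30.7% counted within product.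

(The earlier runs and the new flask were computed for an exercise; noise was put on by code.)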